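The catalyst stands on both sides of each step that uses it, so its amount stays constant and it is thinned by the feed alone, by a factor of 1.10. With the catalyst held fixed, each step is pseudo-first-order in its organic species, and the charge of starting material sets the scale of the flask but not its proportions.

    starting material + catalyst → catalyst + target (k1 = 680 M⁻¹ min⁻¹)
    starting material → side product (k2 = 0.23 min⁻¹)
    catalyst + target → catalyst + over-reaction product (k3 = 13 M⁻¹ min⁻¹)
    target + catalyst ⇌ isomer of the product + catalyst, rate k4*[catalyst]*[target] forward; the back reaction follows from the equilibrium constant (K4 = 12, k4 = 13 M⁻¹ min⁻¹)

| setting | oak | larch | birch | elm |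
|---|---|---|---|---|
| starting material | 0.60 M (fed, over 2.5 min) | 1.0 M (fed, over 2.5 min) | 1.5 M (fed, over 2.5 min) | 2.5 M (fed, over 2.5 min) |
| catalyst | 0.82 mM | 0.82 mM | 0.82 mM | 0.82 mM |
| time | 12 min | 12 min | 12 min | 12 min |
| remark | the fed solution adds 0.10 times the starting volume | the fed solution adds 0.10 times the starting volume | the fed solution adds 0.10 times the starting volume | the fed solution adds 0.10 times the starting volume |

- [target] at the end for oak, larch, birch, elm, in this order
- the shape of the row from first to last (falls all the way / hardly changes / rises all the way / falls, then rises / rises, then falls)

The first setting to turn is that charge, and it is the one the flasks differ in. Its effect can be put into one number: Y, the target standing at the end per unit of starting material charged. Reckoned at full dilution, step 1 consumes starting material with a constant of 0.507 min⁻¹, which is faster than the 0.23 min⁻¹ of step 2, so a share of 0.688 becomes target. Over-reaction and isomerisation then take target with a joint constant of 0.0194 min⁻¹. Counting that loss from the end of the feed leaves 0.832 of the target, and the final volume divides the amount by 1.10. The back reaction is dropped in this reckoning: its rate is the forward rate times the ratio of isomer to target, divided by 12, and with half of the lost target reckoned as isomer, it comes by hand to 0.00841 of the forward rate at the end of the run. So Y is 0.520, and by hand the row is 0.312 M, 0.520 M, 0.780 M and 1.30 M, rising with the charge.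

The second setting is the run time. Starting material has a half-life of 0.941 min under steps 1 and 2 together, much shorter than the 12 min of the run. By hand, hardly any of what stood at the end of the feed remains at the end, and from then on target falls slowly at 0.0194 min⁻¹.

The forecast reads 0.314 M, 0.524 M, 0.786 M and 1.31 M, rises all the way, slightly above this reckoning at elm, and says “End [target] therefore scales exactly with dose”.

The simulation gives 0.315 M, 0.524 M, 0.786 M and 1.31 M, rises all the way. Side product ends at 30.8% of the charge in oak and at 30.8% of the charge in elm. With Y at 0.520, the oak charge of 0.60 M stands for 0.312 M of target, and oak holds 0.315 M. The elm charge of 2.5 M stands for 1.30 M, and elm holds 1.31 M.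

(The constants used here come from no measurement; no experiment stands behind them.)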